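**Plan**
- Enabling feature: in the pyran ring, C1 carries the chromone and lies between O2 and the ring-fusion carbon C7a. This O2–C1–C7a array is what an aldehyde carbon becomes when its oxocarbenium ion is trapped by the CH end of a C4a=C7a cyclopentene (Prins cyclisation).
- Retrosynthesis: first the C3–acyl bond (Stille acylation of a C3 stannane made from the C3 lactone); then C3=O and H4a are taken back to C3H2 and a C4=C4a alkene; then O2–C1 and C1–C7a are cut together, giving chromone aldehyde 17 and cyclopentenyl propanol 9.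
- Forward: the cyclopentene ring comes from enyne metathesis of a citronellene-derived enyne, the chromone ring from acetophenone 10 and CS2; the pyran ring closes in the Prins step; the 3-methylbutanoyl chain is joined last.
- Stereochemistry: C7 from (S)-β-citronellene; C7a by attack anti to the C7 methyl; C1 by the chair of the (E)-oxocarbenium ion; C4a by hydrogenation syn to H7a (cis ring fusion).

Key step: step 11

Remarks: The bicycle is numbered as cyclopenta[c]pyran (C1 chromonyl, O2, C3, C4, C4a, C5–C7, C7a). Alcohol 9 is used as the mixture of C4 epimers, because C4 becomes trigonal in step 11. Lactone 22 is likewise carried as either C4 epimer. The cis ring fusion is assumed to be the more stable arrangement at C4a.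

**Step 1**
Reactants: 1 (3S)-3,7-dimethylocta-1,6-diene [(S)-β-citronellene]
Product: 3 (4S)-4-methylhex-5-enal, via ozonide 2 (not isolated)
Conditions: O3, CH2Cl2, −78 °C, Sudan Red 7B as end-point indicator; then Me2S, −78 °C → rt
Reagents that add atoms: ozone, [O-][O+]=O
Why: Ozonolysis with reductive work-up; the electron-rich trisubstituted alkene reacts far faster than the vinyl group, so ozone dosed against the dye should cleave only the isopropylidene end and leave the stereocenter untouched.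

**Step 2**
Reactants: 3 (4S)-4-methylhex-5-enal
Product: 4 (3S)-3-methylhept-1-en-6-yne
Conditions: dimethyl (1-diazo-2-oxopropyl)phosphonate, K2CO3, MeOH, 0 °C → rt
Reagents that add atoms: dimethyl (1-diazo-2-oxopropyl)phosphonate, COP(=O)(OC)C(=[N+]=[N-])C(C)=O
Why: Ohira–Bestmann (Seyferth–Gilbert) homologation of an aldehyde to the terminal alkyne under mild carbonate conditions; the stereocenter is γ to the carbonyl and cannot epimerise.

**Step 3**
Reactants: 4 (3S)-3-methylhept-1-en-6-yne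
Product: 6 (3S)-3-methyloct-1-en-6-yne, via lithium acetylide 5 (not isolated)
Conditions: n-BuLi, THF, −78 °C; then MeI, −78 °C → rt
Reagents that add atoms: iodomethane, CI
Why: Acetylide alkylation (deprotonation of the terminal alkyne, then SN2 on iodomethane) installs the carbon that becomes the C4 methyl group.

**Step 4**
Reactants: 6 (3S)-3-methyloct-1-en-6-yne
Product: 7 (3S)-3-methyl-1-(prop-1-en-2-yl)cyclopent-1-ene
Conditions: second-generation Grubbs catalyst (H2IMes)(PCy3)Cl2Ru=CHPh (3 mol %), CH2Cl2, 40 °C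
Reagents that add atoms: none
Why: Ring-closing enyne metathesis of a 1,6-enyne in the exo mode gives the 1-alkenylcyclopentene with the ring alkene CH next to the methyl-bearing stereocenter, which is not involved.

**Step 5**
Reactants: 7 (3S)-3-methyl-1-(prop-1-en-2-yl)cyclopent-1-ene
Product: 9 2-[(3S)-3-methylcyclopent-1-en-1-yl]propan-1-ol (both C2 epimers), via B-alkyl-9-BBN adduct 8 (not isolated)
Conditions: 9-BBN, THF, 0 °C → rt; then NaOH, H2O2, 0 °C
Reagents that add atoms: hydrogen peroxide, OO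
Why: Hydroboration–oxidation; 9-BBN adds to the 1,1-disubstituted terminal alkene much faster than to the trisubstituted ring alkene and places boron on CH2, and the new side-chain stereocenter, formed without control, is removed in step 11.

**Step 6**
Reactants: 10 1-(2-hydroxy-6-methylphenyl)ethanone
Product: 11 4-hydroxy-5-methyl-2H-chromene-2-thione
Conditions: KOt-Bu (3 equiv), CS2, THF, 0 °C → rt; then aq. HCl
Reagents that add atoms: carbon disulfide, S=C=S
Why: Claisen-type addition of the ketone enolate to CS2 followed by ring closure of the phenoxide onto the dithioate with loss of hydrosulfide builds the pyranone ring with sulfur at chromone C2.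

**Step 7**
Reactants: 11 4-hydroxy-5-methyl-2H-chromene-2-thione
Product: 12 5-methyl-2-(methylsulfanyl)-4H-chromen-4-one
Conditions: MeI, K2CO3, acetone, rt
Reagents that add atoms: iodomethane, CI
Why: S-Alkylation of the thione (the soft sulfur is the nucleophilic site) fixes the 4H-chromen-4-one tautomer.

**Step 8**
Reactants: 12 5-methyl-2-(methylsulfanyl)-4H-chromen-4-one
Product: 14 5-methyl-2-(methylsulfonyl)-4H-chromen-4-one, via sulfoxide 13 (not isolated)
Conditions: mCPBA (2.2 equiv), CH2Cl2, 0 °C → rt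
Reagents that add atoms: 3-chloroperbenzoic acid, O=C(OO)c1cccc(Cl)c1
Why: Peracid oxidation of the sulfide to the sulfone turns the C2 substituent into a leaving group, and the pyranone alkene is too electron-poor to be epoxidised.

**Step 9**
Reactants: 14 5-methyl-2-(methylsulfonyl)-4H-chromen-4-one
Product: 15 2-methoxy-5-methyl-4H-chromen-4-one
Conditions: NaOMe, MeOH/THF, 0 °C
Reagents that add atoms: sodium methoxide, [Na+].[O-]C
Why: Addition–elimination (vinylogous acyl substitution) at chromone C2 displaces methanesulfinate by methoxide and gives the 2-methoxychromone, not the isomeric 4-methoxycoumarin.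

**Step 10**
Reactants: 15 2-methoxy-5-methyl-4H-chromen-4-one
Product: 17 2-methoxy-5-methyl-4-oxo-4H-chromene-3-carbaldehyde, via iminium salt 16 (not isolated)
Conditions: POCl3, DMF, 0 → 50 °C; then aq. NaOAc, 0 °C
Reagents that add atoms: N,N-dimethylformamide, CN(C)C=O; water, O
Why: Vilsmeier–Haack formylation at chromone C3, the nucleophilic α-carbon of the ketene-acetal-like C2=C3 bond, followed by buffered hydrolysis of the iminium salt.

**Step 11**
Reactants: 9 2-[(3S)-3-methylcyclopent-1-en-1-yl]propan-1-ol; 17 2-methoxy-5-methyl-4-oxo-4H-chromene-3-carbaldehyde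
Product: 20 2-methoxy-5-methyl-3-[(1R,7S,7aR)-4,7-dimethyl-1,3,5,6,7,7a-hexahydrocyclopenta[c]pyran-1-yl]-4H-chromen-4-one, via oxocarbenium triflate 18 (not isolated), via C4a carbocation 19 (not isolated)
Conditions: Me3SiOTf (1.2 equiv), CH2Cl2, −78 → −20 °C; then Et3N
Reagents that add atoms: none
Why: Silyl triflate-promoted condensation of 9 with 17 gives the (E)-oxocarbenium ion 18, stabilised by the 2-methoxypyranone π system; C1 is then attacked by the less substituted alkene carbon C7a, the charge moves to the tertiary C4a (cation 19), and the C4 proton is lost, which is a Prins cyclisation of a homoallylic alcohol with an aldehyde ending in elimination. The pyran ring closes in the 6-endo-trig mode through a chair. C7a is set by approach of C1 to the cyclopentene face opposite the adjacent C7 methyl group. C1 is set relative to C7a by the chair, in which the chromonyl group of the (E)-ion and the C7a–C7 bond (trans to the tether on the alkene) are both equatorial, so H1 and H7a end up trans-diaxial. The step needs proton loss towards C4 and not C5 or C7a: the C4=C4a alkene is tetrasubstituted and, unlike C4a=C7a, does not push the equatorial chromonyl group into allylic strain with C7, triflate is too weak a nucleophile to capture 19, and the acid present should return any C4a=C5 isomer through 19 on warming. Both C4 epimers of 9 converge because C4 becomes trigonal.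

**Step 12**
Reactants: 20 2-methoxy-5-methyl-3-[(1R,7S,7aR)-4,7-dimethyl-1,3,5,6,7,7a-hexahydrocyclopenta[c]pyran-1-yl]-4H-chromen-4-one
Product: 21 (1R,7S,7aR)-1-(2-methoxy-5-methyl-4-oxo-4H-chromen-3-yl)-4,7-dimethyl-5,6,7,7a-tetrahydrocyclopenta[c]pyran-3(1H)-one
Conditions: CrO3, 3,5-dimethylpyrazole, CH2Cl2, −20 °C
Reagents that add atoms: chromium trioxide, O=[Cr](=O)=O
Why: Allylic oxidation by hexavalent chromium; C3H2 is the only position both allylic to the electron-rich tetrasubstituted alkene and α to the ring oxygen, so it should be oxidised to the enelactone without touching a stereocenter.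

**Step 13**
Reactants: 21 (1R,7S,7aR)-1-(2-methoxy-5-methyl-4-oxo-4H-chromen-3-yl)-4,7-dimethyl-5,6,7,7a-tetrahydrocyclopenta[c]pyran-3(1H)-one
Product: 22 (1R,4aS,7S,7aR)-1-(2-methoxy-5-methyl-4-oxo-4H-chromen-3-yl)-4,7-dimethylhexahydrocyclopenta[c]pyran-3(1H)-one (either C4 epimer)
Conditions: H2 (3 atm), PtO2, EtOAc, rt
Reagents that add atoms: none
Why: Heterogeneous catalytic hydrogenation of the enoate, as with related unsaturated iridoid lactones; hydrogen should add syn to H7a, on the face from which C1 and C7 bend away, giving the cis-fused (4aS) lactone, while the fully substituted push–pull alkene of the chromone is left alone and the C4 centre formed is erased in step 14.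

**Step 14**
Reactants: 22 (1R,4aS,7S,7aR)-1-(2-methoxy-5-methyl-4-oxo-4H-chromen-3-yl)-4,7-dimethylhexahydrocyclopenta[c]pyran-3(1H)-one
Product: 24 (1R,4aS,7S,7aR)-1-(2-methoxy-5-methyl-4-oxo-4H-chromen-3-yl)-4,7-dimethyl-1,4a,5,6,7,7a-hexahydrocyclopenta[c]pyran-3-yl diphenyl phosphate, via potassium enolate 23 (not isolated)
Conditions: KN(SiMe3)2, HMPA, THF, −78 °C; then (PhO)2P(O)Cl
Reagents that add atoms: diphenyl chlorophosphate, O=P(Cl)(Oc1ccccc1)Oc1ccccc1
Why: Kinetic enolisation of the lactone at C4 and O-phosphorylation (ketene acetal phosphate formation) gives a stable C(sp2)–O electrophile with the C3=C4 bond in place; the chromone has no enolisable position and C4a is not touched.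

**Step 15**
Reactants: 24 (1R,4aS,7S,7aR)-1-(2-methoxy-5-methyl-4-oxo-4H-chromen-3-yl)-4,7-dimethyl-1,4a,5,6,7,7a-hexahydrocyclopenta[c]pyran-3-yl diphenyl phosphate
Product: 25 2-methoxy-5-methyl-3-[(1R,4aS,7S,7aR)-4,7-dimethyl-3-(trimethylstannyl)-1,4a,5,6,7,7a-hexahydrocyclopenta[c]pyran-1-yl]-4H-chromen-4-one
Conditions: Me3SnSnMe3, Pd(PPh3)4 (5 mol %), LiCl, THF, 65 °C
Reagents that add atoms: hexamethylditin, C[Sn](C)(C)[Sn](C)(C)C
Why: Palladium-catalysed stannylation of a lactone-derived ketene acetal phosphate with a distannane (Stille-type coupling at the C3–O bond by zerovalent palladium) makes C3 a vinyl nucleophile under neutral conditions.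

**Step 16**
Reactants: 25 2-methoxy-5-methyl-3-[(1R,4aS,7S,7aR)-4,7-dimethyl-3-(trimethylstannyl)-1,4a,5,6,7,7a-hexahydrocyclopenta[c]pyran-1-yl]-4H-chromen-4-one; 26 3-methylbutanoyl chloride
Product: 27 2-methoxy-5-methyl-3-[(1R,4aS,7S,7aR)-4,7-dimethyl-3-(3-methylbutanoyl)-1,4a,5,6,7,7a-hexahydrocyclopenta[c]pyran-1-yl]-4H-chromen-4-one
Conditions: Pd2(dba)3 (2.5 mol %), P(2-furyl)3, toluene, 60 °C
Reagents that add atoms: none
Why: Stille acylation; zerovalent palladium inserts into the acyl chloride and the α-alkoxyvinylstannane transfers C3, giving the α-alkoxy enone of the target with all four stereocenters as spectators.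

**Compound list**
1 | (3S)-3,7-dimethylocta-1,6-diene, (S)-β-citronellene | C=C[C@@H](C)CCC=C(C)C | starting material
2 | 3,3-dimethyl-5-[(3S)-3-methylpent-4-en-1-yl]-1,2,4-trioxolane (ozonide) | C=C[C@@H](C)CCC1OOC(C)(C)O1 | intermediate (not isolated)
3 | (4S)-4-methylhex-5-enal | C=C[C@@H](C)CCC=O | intermediate
4 | (3S)-3-methylhept-1-en-6-yne | C=C[C@@H](C)CCC#C | intermediate
5 | lithium (5S)-5-methylhept-6-en-1-yn-1-ide | C=C[C@@H](C)CCC#C[Li] | intermediate (not isolated)
6 | (3S)-3-methyloct-1-en-6-yne | C=C[C@@H](C)CCC#CC | intermediate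
7 | (3S)-3-methyl-1-(prop-1-en-2-yl)cyclopent-1-ene | CC(=C)C1=C[C@@H](C)CC1 | intermediate
8 | 9-{2-[(3S)-3-methylcyclopent-1-en-1-yl]propyl}-9-borabicyclo[3.3.1]nonane | CC(CB1C2CCCC1CCC2)C1=C[C@@H](C)CC1 | intermediate (not isolated)
9 | 2-[(3S)-3-methylcyclopent-1-en-1-yl]propan-1-ol (C2 epimers) | OCC(C)C1=C[C@@H](C)CC1 | intermediate
10 | 1-(2-hydroxy-6-methylphenyl)ethanone | CC(=O)c1c(C)cccc1O | starting material
11 | 4-hydroxy-5-methyl-2H-chromene-2-thione | Cc1cccc2oc(=S)cc(O)c12 | intermediate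
12 | 5-methyl-2-(methylsulfanyl)-4H-chromen-4-one | CSc1cc(=O)c2c(C)cccc2o1 | intermediate
13 | 5-methyl-2-(methylsulfinyl)-4H-chromen-4-one (racemic at sulfur) | CS(=O)c1cc(=O)c2c(C)cccc2o1 | intermediate (not isolated)
14 | 5-methyl-2-(methylsulfonyl)-4H-chromen-4-one | CS(=O)(=O)c1cc(=O)c2c(C)cccc2o1 | intermediate
15 | 2-methoxy-5-methyl-4H-chromen-4-one | COc1cc(=O)c2c(C)cccc2o1 | intermediate
16 | [(2-methoxy-5-methyl-4-oxo-4H-chromen-3-yl)methylidene]dimethylammonium dichlorophosphate | COc1oc2cccc(C)c2c(=O)c1C=[N+](C)C.[O-]P(=O)(Cl)Cl | intermediate (not isolated)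
17 | 2-methoxy-5-methyl-4-oxo-4H-chromene-3-carbaldehyde | COc1oc2cccc(C)c2c(=O)c1C=O | intermediate
18 | (E)-[(2-methoxy-5-methyl-4-oxo-4H-chromen-3-yl)methylidene]{2-[(3S)-3-methylcyclopent-1-en-1-yl]propyl}oxonium triflate | COc1oc2cccc(C)c2c(=O)c1/C=[O+]/CC(C)C1=C[C@@H](C)CC1.[O-]S(=O)(=O)C(F)(F)F | intermediate (not isolated)
19 | (1R,7S,7aS)-1-(2-methoxy-5-methyl-4-oxo-4H-chromen-3-yl)-4,7-dimethylhexahydrocyclopenta[c]pyran-4a(1H)-ylium triflate | COc1oc2cccc(C)c2c(=O)c1[C@@H]1OCC(C)[C+]2CC[C@H](C)[C@H]21.[O-]S(=O)(=O)C(F)(F)F | intermediate (not isolated)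
20 | 2-methoxy-5-methyl-3-[(1R,7S,7aR)-4,7-dimethyl-1,3,5,6,7,7a-hexahydrocyclopenta[c]pyran-1-yl]-4H-chromen-4-one | COc1oc2cccc(C)c2c(=O)c1[C@@H]1OCC(C)=C2CC[C@H](C)[C@H]21 | intermediate
21 | (1R,7S,7aR)-1-(2-methoxy-5-methyl-4-oxo-4H-chromen-3-yl)-4,7-dimethyl-5,6,7,7a-tetrahydrocyclopenta[c]pyran-3(1H)-one | COc1oc2cccc(C)c2c(=O)c1[C@@H]1OC(=O)C(C)=C2CC[C@H](C)[C@H]21 | intermediate
22 | (1R,4aS,7S,7aR)-1-(2-methoxy-5-methyl-4-oxo-4H-chromen-3-yl)-4,7-dimethylhexahydrocyclopenta[c]pyran-3(1H)-one (either C4 epimer) | COc1oc2cccc(C)c2c(=O)c1[C@@H]1OC(=O)C(C)[C@H]2CC[C@H](C)[C@H]21 | intermediate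
23 | potassium (1R,4aS,7S,7aR)-1-(2-methoxy-5-methyl-4-oxo-4H-chromen-3-yl)-4,7-dimethyl-1,4a,5,6,7,7a-hexahydrocyclopenta[c]pyran-3-olate | COc1oc2cccc(C)c2c(=O)c1[C@@H]1OC([O-])=C(C)[C@H]2CC[C@H](C)[C@H]21.[K+] | intermediate (not isolated)
24 | (1R,4aS,7S,7aR)-1-(2-methoxy-5-methyl-4-oxo-4H-chromen-3-yl)-4,7-dimethyl-1,4a,5,6,7,7a-hexahydrocyclopenta[c]pyran-3-yl diphenyl phosphate | COc1oc2cccc(C)c2c(=O)c1[C@@H]1OC(OP(=O)(Oc3ccccc3)Oc3ccccc3)=C(C)[C@H]2CC[C@H](C)[C@H]21 | intermediate
25 | 2-methoxy-5-methyl-3-[(1R,4aS,7S,7aR)-4,7-dimethyl-3-(trimethylstannyl)-1,4a,5,6,7,7a-hexahydrocyclopenta[c]pyran-1-yl]-4H-chromen-4-one | COc1oc2cccc(C)c2c(=O)c1[C@@H]1OC([Sn](C)(C)C)=C(C)[C@H]2CC[C@H](C)[C@H]21 | intermediate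
26 | 3-methylbutanoyl chloride | CC(C)CC(Cl)=O | starting material
27 | 2-methoxy-5-methyl-3-[(1R,4aS,7S,7aR)-4,7-dimethyl-3-(3-methylbutanoyl)-1,4a,5,6,7,7a-hexahydrocyclopenta[c]pyran-1-yl]-4H-chromen-4-one | COc1oc2cccc(C)c2c(=O)c1[C@@H]1OC(C(=O)CC(C)C)=C(C)[C@H]2CC[C@H](C)[C@H]21 | target

**Step count and risks**
Total: 16 steps. Longest linear sequence: 11 steps (steps 1–5, then 11–16; the chromone branch, steps 6–10 then 11–16, is equally long).

Steps most likely to fail:

1. Step 11. The cation formed on ring closure may lose a proton from C5 or C7a instead of C4, giving alkene regio-isomers and eroding C7a; some cyclisation may also occur on the face bearing the C7 methyl. The fallback sets out from 4 and comes back at 22; it ends the cyclisation by loss of silicon instead of a proton, which fixes the alkene at C4=C4a. Alkyne 4 is C-silylated (n-BuLi, PhMe2SiCl) to the silyl enyne dimethyl[(5S)-5-methylhept-6-en-1-yn-1-yl]phenylsilane F1. Enyne metathesis with the catalyst of step 4 under ethylene gives the 2-silyl diene dimethyl{1-[(3S)-3-methylcyclopent-1-en-1-yl]ethenyl}phenylsilane F2. 9-BBN followed by NaBO3·4H2O gives the β-hydroxy allylsilane 2-[dimethyl(phenyl)silyl]-2-[(3S)-3-methylcyclopent-1-en-1-yl]ethan-1-ol F3. With 17 and Me3SiOTf at −78 °C this should undergo the allylsilane-terminated oxocarbenium cyclisation to the C4-unsubstituted dihydropyran 2-methoxy-5-methyl-3-[(1R,7S,7aR)-7-methyl-1,3,5,6,7,7a-hexahydrocyclopenta[c]pyran-1-yl]-4H-chromen-4-one F4. Only the silyl epimer whose anti attack is also anti to the C7 methyl is expected to react cleanly, so the epimers of F3 may need separating. Oxidation as in step 12 gives the enelactone (1R,7S,7aR)-1-(2-methoxy-5-methyl-4-oxo-4H-chromen-3-yl)-7-methyl-5,6,7,7a-tetrahydrocyclopenta[c]pyran-3(1H)-one F5. Hydrogenation as in step 13, now of a trisubstituted enoate, gives the lactone (1R,4aR,7S,7aR)-1-(2-methoxy-5-methyl-4-oxo-4H-chromen-3-yl)-7-methylhexahydrocyclopenta[c]pyran-3(1H)-one F6. α-Methylation (LiN(SiMe3)2, MeI, THF, −78 °C) then gives 22.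

2. Step 13. Hydrogen may be delivered to the face anti to H7a (trans ring fusion), the tetrasubstituted enoate may react slowly, or the C1–O2 bond may be hydrogenolysed. The fallback sets out from 21 and comes back at 27; it gives up kinetic face control and corrects C4a at the end under thermodynamic control. Enelactone 21 is reduced by hydride conjugate addition (NiCl2·6H2O, NaBH4, MeOH, 0 °C). Any trans-fused lactone (1R,4aR,7S,7aR)-1-(2-methoxy-5-methyl-4-oxo-4H-chromen-3-yl)-4,7-dimethylhexahydrocyclopenta[c]pyran-3(1H)-one F7 is taken through the chemistry of steps 14–16: first to the trans-fused ketene acetal phosphate F8, then to the trans-fused stannane F9, then to the C4a epimer of the target F10. F10 is equilibrated with DBU in warm toluene through the extended enolate of the enone (deprotonation at C4a). Reprotonation should favour the cis-fused 27, in which C5 can sit pseudo-axial and avoid the C4 methyl group.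

3. Step 16. The acid-labile α-alkoxyvinylstannane may be protodestannylated, or transmetallation at the fully substituted C3 may be too slow. The fallback sets out from 22 and comes back at 27; it reverses the roles so that C3 adds to an aldehyde. Lactone 22 is converted (KN(SiMe3)2, PhNTf2, HMPA, THF, −78 °C) to the ketene acetal triflate (1R,4aS,7S,7aR)-1-(2-methoxy-5-methyl-4-oxo-4H-chromen-3-yl)-4,7-dimethyl-1,4a,5,6,7,7a-hexahydrocyclopenta[c]pyran-3-yl trifluoromethanesulfonate F11. Nozaki–Hiyama–Kishi coupling with 3-methylbutanal (CrCl2, catalytic NiCl2, DMF) gives the allylic alcohol 3-[(1R,4aS,7S,7aR)-3-(1-hydroxy-3-methylbutyl)-4,7-dimethyl-1,4a,5,6,7,7a-hexahydrocyclopenta[c]pyran-1-yl]-2-methoxy-5-methyl-4H-chromen-4-one F12. Oxidation with Dess–Martin periodinane gives 27.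

**Further compounds**
F1 | step 11 | dimethyl[(5S)-5-methylhept-6-en-1-yn-1-yl]phenylsilane | C=C[C@@H](C)CCC#C[Si](C)(C)c1ccccc1
F2 | step 11 | dimethyl{1-[(3S)-3-methylcyclopent-1-en-1-yl]ethenyl}phenylsilane | C=C([Si](C)(C)c1ccccc1)C1=C[C@@H](C)CC1
F3 | step 11 | 2-[dimethyl(phenyl)silyl]-2-[(3S)-3-methylcyclopent-1-en-1-yl]ethan-1-ol | OCC([Si](C)(C)c1ccccc1)C1=C[C@@H](C)CC1
F4 | step 11 | 2-methoxy-5-methyl-3-[(1R,7S,7aR)-7-methyl-1,3,5,6,7,7a-hexahydrocyclopenta[c]pyran-1-yl]-4H-chromen-4-one | COc1oc2cccc(C)c2c(=O)c1[C@@H]1OCC=C2CC[C@H](C)[C@H]21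
F5 | step 11 | (1R,7S,7aR)-1-(2-methoxy-5-methyl-4-oxo-4H-chromen-3-yl)-7-methyl-5,6,7,7a-tetrahydrocyclopenta[c]pyran-3(1H)-one | COc1oc2cccc(C)c2c(=O)c1[C@@H]1OC(=O)C=C2CC[C@H](C)[C@H]21
F6 | step 11 | (1R,4aR,7S,7aR)-1-(2-methoxy-5-methyl-4-oxo-4H-chromen-3-yl)-7-methylhexahydrocyclopenta[c]pyran-3(1H)-one | COc1oc2cccc(C)c2c(=O)c1[C@@H]1OC(=O)C[C@H]2CC[C@H](C)[C@H]21
F7 | step 13 | (1R,4aR,7S,7aR)-1-(2-methoxy-5-methyl-4-oxo-4H-chromen-3-yl)-4,7-dimethylhexahydrocyclopenta[c]pyran-3(1H)-one | COc1oc2cccc(C)c2c(=O)c1[C@@H]1OC(=O)C(C)[C@@H]2CC[C@H](C)[C@H]21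
F8 | step 13 | (1R,4aR,7S,7aR)-1-(2-methoxy-5-methyl-4-oxo-4H-chromen-3-yl)-4,7-dimethyl-1,4a,5,6,7,7a-hexahydrocyclopenta[c]pyran-3-yl diphenyl phosphate | COc1oc2cccc(C)c2c(=O)c1[C@@H]1OC(OP(=O)(Oc3ccccc3)Oc3ccccc3)=C(C)[C@@H]2CC[C@H](C)[C@H]21
F9 | step 13 | 2-methoxy-5-methyl-3-[(1R,4aR,7S,7aR)-4,7-dimethyl-3-(trimethylstannyl)-1,4a,5,6,7,7a-hexahydrocyclopenta[c]pyran-1-yl]-4H-chromen-4-one | COc1oc2cccc(C)c2c(=O)c1[C@@H]1OC([Sn](C)(C)C)=C(C)[C@@H]2CC[C@H](C)[C@H]21
F10 | step 13 | 2-methoxy-5-methyl-3-[(1R,4aR,7S,7aR)-4,7-dimethyl-3-(3-methylbutanoyl)-1,4a,5,6,7,7a-hexahydrocyclopenta[c]pyran-1-yl]-4H-chromen-4-one | COc1oc2cccc(C)c2c(=O)c1[C@@H]1OC(C(=O)CC(C)C)=C(C)[C@@H]2CC[C@H](C)[C@H]21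
F11 | step 16 | (1R,4aS,7S,7aR)-1-(2-methoxy-5-methyl-4-oxo-4H-chromen-3-yl)-4,7-dimethyl-1,4a,5,6,7,7a-hexahydrocyclopenta[c]pyran-3-yl trifluoromethanesulfonate | COc1oc2cccc(C)c2c(=O)c1[C@@H]1OC(OS(=O)(=O)C(F)(F)F)=C(C)[C@H]2CC[C@H](C)[C@H]21
F12 | step 16 | 3-[(1R,4aS,7S,7aR)-3-(1-hydroxy-3-methylbutyl)-4,7-dimethyl-1,4a,5,6,7,7a-hexahydrocyclopenta[c]pyran-1-yl]-2-methoxy-5-methyl-4H-chromen-4-one (carbinol epimers) | COc1oc2cccc(C)c2c(=O)c1[C@@H]1OC(C(O)CC(C)C)=C(C)[C@H]2CC[C@H](C)[C@H]21
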